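**Assumption:** locants C1–C15 follow germacrane numbering of the target (C6/C7 lactone fusion, C8 glycidate, C9 acetate, C14 = ester carbon on C10, C15 = methyl on C4); compound 16 is (S)-glyceraldehyde carrying its isopropylidene protecting group.

## Retrosynthetic overview

1. Target ⇐ 8-O-acylation with (S)-2-methylglycidic acid and 9-O-acetylation of the macrocyclic hydroxy lactone 21.
2. Key disconnection C7–C8: a samarium ketyl radical at C8 adds to C7 of a 3-(acetoxymethyl)butenolide; loss of acetate unveils the α-methylene lactone while the ten-membered ring closes (sets C7 and C8).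
3. Seco aldehyde 20 ⇐ C9–C10 union of the (Z)-α-bromoacrylate 15 with (S)-glyceraldehyde acetonide (sets C9; the auxiliary carbon is later excised).
4. Butenolide ⇐ ring-closing metathesis ⇐ vinyl addition to a cis-epoxy aldehyde (sets C6) ⇐ Sharpless epoxidation (sets C4, C5).
5. C1–C6 with ring-fixed Z geometry ⇐ ozonolytic opening of 3-methylcyclohex-2-enone. Ring order: oxirane → butenolide → ten-membered carbocycle.

## Route

**Step 1**
Reactants: 1 3-methylcyclohex-2-en-1-one
Product: 3 (2Z)-3-methyl-6-oxohex-2-enoic acid, via silyl dienol ether 2 (not isolated)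
Conditions: LiN(iPr)2, THF, −78 °C; Me3SiCl; then O3 (1.0 equiv), CH2Cl2/MeOH, −78 °C; Me2S; H2O
Reagents that add atoms: ozone [O-][O+]=O; chlorotrimethylsilane C[Si](C)(C)Cl (its silyl group is present only in 2)
Why: Kinetic α′-enolisation and silylation give the cross-conjugated silyl dienol ether, whose electron-rich enol ether bond is cleaved selectively (ozonolysis of a silyl enol ether) to the C6 acid and C1 aldehyde, the former ring fixing the Z geometry of C4=C5.

**Step 2**
Reactants: 3 (2Z)-3-methyl-6-oxohex-2-enoic acid; 4 methyl tribromoacetate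
Product: 5 (2Z,6Z)-7-bromo-8-methoxy-3-methyl-8-oxoocta-2,6-dienoic acid
Conditions: CrCl2 (6 equiv), THF, 25 °C
Reagents that add atoms: none
Why: Divalent-chromium olefination of an aldehyde with a trihaloacetate (Falck–Mioskowski reaction: chromium Reformatsky addition, then reductive anti-elimination) gives the α-bromoacrylate with bromine cis to the chain, the acid being carried as its chromium carboxylate.

**Step 3**
Reactants: 5 bromoacrylate acid
Product: 7 methyl (2Z,6Z)-2-bromo-8-hydroxy-6-methylocta-2,6-dienoate, via mixed anhydride 6 (not isolated)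
Conditions: i-BuOCOCl, N-methylmorpholine, THF, −15 °C; then NaBH4, H2O, −15 → 0 °C
Reagents that add atoms: isobutyl chloroformate CC(C)COC(=O)Cl (its carbonate unit is present only in 6)
Why: Mixed-anhydride activation lets borohydride reduce only the carboxyl group to the Z allylic alcohol, leaving the methyl ester and vinyl bromide untouched.

**Step 4**
Reactants: 7 Z allylic alcohol
Product: 8 methyl (2Z)-2-bromo-5-[(2R,3S)-3-(hydroxymethyl)-2-methyloxiran-2-yl]pent-2-enoate
Conditions: Ti(OiPr)4 (10 mol%), L-(+)-diethyl tartrate (12 mol%), t-BuOOH, 4 Å MS, CH2Cl2, −20 °C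
Reagents that add atoms: tert-butyl hydroperoxide CC(C)(C)OO
Why: Sharpless asymmetric epoxidation with the L-(+)-tartrate converts this nerol-type Z allylic alcohol into the (2S,3R)-2,3-epoxy alcohol (about 90% ee expected), which sets C4 (R) and C5 and the cis relation of C3 and C6; the electron-poor bromoacrylate is inert.

**Step 5**
Reactants: 8 epoxy alcohol
Product: 9 methyl (2Z)-2-bromo-5-[(2R,3R)-3-formyl-2-methyloxiran-2-yl]pent-2-enoate
Conditions: Dess–Martin periodinane, CH2Cl2, 0 °C
Reagents that add atoms: none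
Why: Dess–Martin oxidation gives the cis-epoxy aldehyde without epimerisation at C5 (the descriptor changes only by CIP priority).

**Step 6**
Reactants: 9 epoxy aldehyde; 10 vinylmagnesium bromide
Product: 11 methyl (2Z)-2-bromo-5-{(2R,3S)-3-[(1S)-1-hydroxyprop-2-en-1-yl]-2-methyloxiran-2-yl}pent-2-enoate
Conditions: CH2=CHMgBr (1.2 equiv), THF, −78 °C; then H2O
Reagents that add atoms: none
Why: Felkin–Anh (polar) addition anti to the epoxide C–O bond, reinforced by the cis C3 substituent, sets C6 (S) with the new hydroxyl anti to the epoxide oxygen; the aldehyde reacts far faster than the ester or vinyl bromide at −78 °C.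

**Step 7**
Reactants: 12 2-(bromomethyl)prop-2-enoic acid
Product: 13 2-(acetoxymethyl)prop-2-enoic acid
Conditions: KOAc (5 equiv), AcOH, 60 °C
Reagents that add atoms: potassium acetate CC(=O)[O-].[K+]
Why: Allylic substitution (SN2 and SN2′ give the same product) of the activated bromide by acetate, which is in large excess over the substrate carboxylate.

**Step 8**
Reactants: 11 allylic alcohol; 13 2-(acetoxymethyl)prop-2-enoic acid
Product: 14 methyl (2Z)-5-{(2R,3S)-3-[(1S)-1-{[2-(acetoxymethyl)prop-2-enoyl]oxy}prop-2-en-1-yl]-2-methyloxiran-2-yl}-2-bromopent-2-enoate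
Conditions: DIC, DMAP (10 mol%), CH2Cl2, 0 °C
Reagents that add atoms: none
Why: Steglich esterification acylates the C6 hydroxyl with retention and installs all four lactone carbons (C7, C11, C12, C13) with the future leaving group on C13.

**Step 9**
Reactants: 14 diene ester
Product: 15 methyl (2Z)-5-{(2R,3S)-3-[(2S)-4-(acetoxymethyl)-5-oxo-2,5-dihydrofuran-2-yl]-2-methyloxiran-2-yl}-2-bromopent-2-enoate
Conditions: second-generation Hoveyda–Grubbs catalyst (5 mol%), toluene, 80 °C
Reagents that add atoms: none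
Why: Ring-closing metathesis of the acrylate with the terminal vinyl group forms the butenolide (five-membered ring, ethene lost); the trisubstituted bromoacrylate does not take part and C6 is untouched.

**Step 10**
Reactants: 15 bromoacrylate butenolide; 16 (4S)-2,2-dimethyl-1,3-dioxolane-4-carbaldehyde
Product: 17 methyl (2E)-5-{(2R,3S)-3-[(2S)-4-(acetoxymethyl)-5-oxo-2,5-dihydrofuran-2-yl]-2-methyloxiran-2-yl}-2-{(R)-[(4S)-2,2-dimethyl-1,3-dioxolan-4-yl](hydroxy)methyl}pent-2-enoate
Conditions: CrCl2 (5 equiv), NiCl2 (2 mol%), DMSO, 25 °C; then H2O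
Reagents that add atoms: none
Why: Nozaki–Hiyama–Kishi coupling forms the alkenylchromium with retention of geometry (C2 stays cis to the new C9) and adds it to the aldehyde under Felkin–Anh control anti to the dioxolane oxygen, setting C9 (R) (moderate selectivity, about 3–5:1, expected; epimers separable); epoxide, lactone and esters are inert to the organochromium.

**Step 11**
Reactants: 17 allylic alcohol
Product: 18 methyl (2E)-5-{(2R,3S)-3-[(2S)-4-(acetoxymethyl)-5-oxo-2,5-dihydrofuran-2-yl]-2-methyloxiran-2-yl}-2-{(R)-(tert-butyldimethylsilyloxy)[(4S)-2,2-dimethyl-1,3-dioxolan-4-yl]methyl}pent-2-enoate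
Conditions: TBSOTf, 2,6-lutidine, CH2Cl2, −78 °C
Reagents that add atoms: tert-butyldimethylsilyl triflate CC(C)(C)[Si](C)(C)OS(=O)(=O)C(F)(F)F
Why: Silylation protects O9 with a group that can neither leave nor migrate in the radical step (an acyl group on O9 would be expelled from the α-position of the ketyl).

**Step 12**
Reactants: 18 silyl ether acetonide
Product: 20 methyl (2E)-5-{(2R,3S)-3-[(2S)-4-(acetoxymethyl)-5-oxo-2,5-dihydrofuran-2-yl]-2-methyloxiran-2-yl}-2-[(1R)-1-(tert-butyldimethylsilyloxy)-2-oxoethyl]pent-2-enoate, via diol 19 (not isolated)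
Conditions: PPTS, MeOH, 40 °C; then NaIO4, THF/H2O (pH 7), 0 °C
Reagents that add atoms: none
Why: Mild transacetalisation frees the terminal diol and periodate glycol cleavage (Malaprade reaction) excises the auxiliary carbon to give the C8 aldehyde; the stereocentre that steered C9 is erased and C9 is untouched.

**Step 13**
Reactants: 20 seco aldehyde
Product: 21 methyl (1(10)E,4R,5S,6S,7R,8S,9R)-9-(tert-butyldimethylsilyloxy)-4,5-epoxy-8-hydroxygermacra-1(10),11(13)-dien-6,12-olid-14-oate
Conditions: SmI2 (2.2 equiv, 0.1 M in THF) added over 3 h to 20 (1 mM in THF), −40 °C; then aq. NH4Cl at −40 °C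
Reagents that add atoms: none
Why: Proposed new method: SmI2 reduces the aldehyde to a samarium ketyl radical at C8 that adds in the 10-endo mode to C7 of the samarium-coordinated butenolide, a second electron gives the trivalent samarium enolate, and this expels acetate (E1cB) to unveil the α-methylene lactone without a proton source or later methylenation; C7 is set by attack anti to the C5 substituent (syn attack would force a near-eclipsed C5–C6–C7–C8 torsion), giving the trans-fused lactone, and C8 (S) by a staggered transition state with the bulky O–Sm group antiperiplanar to the enolate carbon C11 and H8 inside; closest known reactions are SmI2 ketyl–olefin cyclisations onto unsaturated esters with ensuing β-elimination, SmI2 eight-membered ring closures and endo radical macrocyclisations onto acrylates.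

**Step 14**
Reactants: 22 (2R)-(2-methyloxiran-2-yl)methanol
Product: 23 (2S)-2-methyloxirane-2-carboxylic acid
Conditions: RuCl3 (2 mol%), NaIO4, MeCN/EtOAc/H2O, 0 → 25 °C
Reagents that add atoms: water O
Why: Sharpless ruthenium tetroxide oxidation of a glycidol to the glycidic acid; the quaternary stereocentre is untouched (the descriptor changes from R to S only by CIP priority).

**Step 15**
Reactants: 21 macrocyclic alcohol; 23 (2S)-2-methyloxirane-2-carboxylic acid
Product: 24 methyl (1(10)E,4R,5S,6S,7S,8S,9R)-9-(tert-butyldimethylsilyloxy)-4,5-epoxy-8-{[(2S)-2-methyloxirane-2-carbonyl]oxy}germacra-1(10),11(13)-dien-6,12-olid-14-oate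
Conditions: DIC, DMAP, CH2Cl2, 0 → 25 °C
Reagents that add atoms: none
Why: Steglich esterification acylates the only free hydroxyl (C8) with retention (the C7 descriptor changes to S only because the silyl ether alters CIP priorities).

**Step 16**
Reactants: 24 silyl ether
Product: 26 methyl (1(10)E,4R,5S,6S,7R,8S,9R)-9-acetoxy-4,5-epoxy-8-{[(2S)-2-methyloxirane-2-carbonyl]oxy}germacra-1(10),11(13)-dien-6,12-olid-14-oate, via alcohol 25 (not isolated)
Conditions: Bu4NF/AcOH (1:1), THF, 25 °C; then Ac2O, Et3N, DMAP (cat.), 0 °C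
Reagents that add atoms: acetic anhydride CC(=O)OC(C)=O
Why: Buffered fluoride desilylation spares both epoxides and the esters, and immediate acetylation of the freed C9 hydroxyl in the same flask prevents migration of the neighbouring C8 ester.

## Compound list

1 | 3-methylcyclohex-2-en-1-one | CC1=CC(=O)CCC1 | starting material
2 | 4-methyl-2-(trimethylsilyloxy)cyclohexa-1,3-diene | CC1=CC(O[Si](C)(C)C)=CCC1 | intermediate
3 | (2Z)-3-methyl-6-oxohex-2-enoic acid | OC(=O)/C=C(/C)CCC=O | intermediate
4 | methyl tribromoacetate | COC(=O)C(Br)(Br)Br | starting material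
5 | (2Z,6Z)-7-bromo-8-methoxy-3-methyl-8-oxoocta-2,6-dienoic acid | OC(=O)/C=C(/C)CC/C=C(\Br)C(=O)OC | intermediate
6 | isobutyl carbonic mixed anhydride of 5 | CC(C)COC(=O)OC(=O)/C=C(/C)CC/C=C(\Br)C(=O)OC | intermediate
7 | methyl (2Z,6Z)-2-bromo-8-hydroxy-6-methylocta-2,6-dienoate | OC/C=C(/C)CC/C=C(\Br)C(=O)OC | intermediate
8 | methyl (2Z)-2-bromo-5-[(2R,3S)-3-(hydroxymethyl)-2-methyloxiran-2-yl]pent-2-enoate | COC(=O)/C(Br)=C/CC[C@@]1(C)O[C@H]1CO | intermediate
9 | methyl (2Z)-2-bromo-5-[(2R,3R)-3-formyl-2-methyloxiran-2-yl]pent-2-enoate | COC(=O)/C(Br)=C/CC[C@@]1(C)O[C@H]1C=O | intermediate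
10 | vinylmagnesium bromide (CH2=CHMgBr) | C=C[Mg]Br | starting material
11 | methyl (2Z)-2-bromo-5-{(2R,3S)-3-[(1S)-1-hydroxyprop-2-en-1-yl]-2-methyloxiran-2-yl}pent-2-enoate | COC(=O)/C(Br)=C/CC[C@@]1(C)O[C@H]1[C@@H](O)C=C | intermediate
12 | 2-(bromomethyl)prop-2-enoic acid | OC(=O)C(=C)CBr | starting material
13 | 2-(acetoxymethyl)prop-2-enoic acid | CC(=O)OCC(=C)C(=O)O | intermediate
14 | methyl (2Z)-5-{(2R,3S)-3-[(1S)-1-{[2-(acetoxymethyl)prop-2-enoyl]oxy}prop-2-en-1-yl]-2-methyloxiran-2-yl}-2-bromopent-2-enoate | COC(=O)/C(Br)=C/CC[C@@]1(C)O[C@H]1[C@@H](OC(=O)C(=C)COC(C)=O)C=C | intermediate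
15 | methyl (2Z)-5-{(2R,3S)-3-[(2S)-4-(acetoxymethyl)-5-oxo-2,5-dihydrofuran-2-yl]-2-methyloxiran-2-yl}-2-bromopent-2-enoate | COC(=O)/C(Br)=C/CC[C@@]1(C)O[C@H]1[C@H]1OC(=O)C(COC(C)=O)=C1 | intermediate
16 | (4S)-2,2-dimethyl-1,3-dioxolane-4-carbaldehyde | O=C[C@@H]1COC(C)(C)O1 | starting material
17 | methyl (2E)-5-{(2R,3S)-3-[(2S)-4-(acetoxymethyl)-5-oxo-2,5-dihydrofuran-2-yl]-2-methyloxiran-2-yl}-2-{(R)-[(4S)-2,2-dimethyl-1,3-dioxolan-4-yl](hydroxy)methyl}pent-2-enoate | CC1(C)OC[C@H](O1)[C@H](O)/C(C(=O)OC)=C\CC[C@@]1(C)O[C@H]1[C@H]1OC(=O)C(COC(C)=O)=C1 | intermediate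
18 | 9-O-tert-butyldimethylsilyl ether of 17 (9R, dioxolane 4S) | CC1(C)OC[C@H](O1)[C@H](O[Si](C)(C)C(C)(C)C)/C(C(=O)OC)=C\CC[C@@]1(C)O[C@H]1[C@H]1OC(=O)C(COC(C)=O)=C1 | intermediate
19 | methyl (2E)-5-{(2R,3S)-3-[(2S)-4-(acetoxymethyl)-5-oxo-2,5-dihydrofuran-2-yl]-2-methyloxiran-2-yl}-2-[(1R,2S)-1-(tert-butyldimethylsilyloxy)-2,3-dihydroxypropyl]pent-2-enoate | OC[C@H](O)[C@H](O[Si](C)(C)C(C)(C)C)/C(C(=O)OC)=C\CC[C@@]1(C)O[C@H]1[C@H]1OC(=O)C(COC(C)=O)=C1 | intermediate
20 | methyl (2E)-5-{(2R,3S)-3-[(2S)-4-(acetoxymethyl)-5-oxo-2,5-dihydrofuran-2-yl]-2-methyloxiran-2-yl}-2-[(1R)-1-(tert-butyldimethylsilyloxy)-2-oxoethyl]pent-2-enoate | O=C[C@H](O[Si](C)(C)C(C)(C)C)/C(C(=O)OC)=C\CC[C@@]1(C)O[C@H]1[C@H]1OC(=O)C(COC(C)=O)=C1 | intermediate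
21 | methyl (1(10)E,4R,5S,6S,7R,8S,9R)-9-(tert-butyldimethylsilyloxy)-4,5-epoxy-8-hydroxygermacra-1(10),11(13)-dien-6,12-olid-14-oate (C2 cis to C9; cis-epoxide; trans-fused lactone) | C=C1C(=O)O[C@H]2[C@H]1[C@H](O)[C@H](O[Si](C)(C)C(C)(C)C)/C(C(=O)OC)=C\CC[C@@]1(C)O[C@@H]21 | intermediate
22 | (2R)-(2-methyloxiran-2-yl)methanol | OC[C@]1(C)CO1 | starting material
23 | (2S)-2-methyloxirane-2-carboxylic acid | OC(=O)[C@]1(C)CO1 | intermediate
24 | methyl (1(10)E,4R,5S,6S,7S,8S,9R)-9-(tert-butyldimethylsilyloxy)-4,5-epoxy-8-{[(2S)-2-methyloxirane-2-carbonyl]oxy}germacra-1(10),11(13)-dien-6,12-olid-14-oate (same spatial arrangement as 21) | C=C1C(=O)O[C@H]2[C@H]1[C@H](OC(=O)[C@]1(C)CO1)[C@H](O[Si](C)(C)C(C)(C)C)/C(C(=O)OC)=C\CC[C@@]1(C)O[C@@H]21 | intermediate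
25 | methyl (1(10)E,4R,5S,6S,7R,8S,9R)-4,5-epoxy-9-hydroxy-8-{[(2S)-2-methyloxirane-2-carbonyl]oxy}germacra-1(10),11(13)-dien-6,12-olid-14-oate | C=C1C(=O)O[C@H]2[C@H]1[C@H](OC(=O)[C@]1(C)CO1)[C@H](O)/C(C(=O)OC)=C\CC[C@@]1(C)O[C@@H]21 | intermediate
26 | methyl (1(10)E,4R,5S,6S,7R,8S,9R)-9-acetoxy-4,5-epoxy-8-{[(2S)-2-methyloxirane-2-carbonyl]oxy}germacra-1(10),11(13)-dien-6,12-olid-14-oate | C=C1C(=O)O[C@H]2[C@H]1[C@H](OC(=O)[C@]1(C)CO1)[C@H](OC(C)=O)/C(C(=O)OC)=C\CC[C@@]1(C)O[C@@H]21 | target

## Step count and risks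

Total steps: 16. Longest linear sequence: 14 (steps 1–6, 8–13, 15, 16); steps 7 and 14 prepare the two acid partners.

**Most likely to fail, 1: step 13 (samarium ketyl macrocyclisation).** The ten-membered closure competes with pinacol dimerisation and simple reduction. The facial selectivity at C7 and C8 rests on a transition-state argument, not on precedent, and an allylsamarium (Barbier-type) pathway could give the C8 epimer. Fallback: setting out from 20, the ring is closed by a polar umpolung allylation with Pd(PPh3)4 (5 mol%) and InI (1.5 equiv) in THF at 25 °C under high dilution. Zerovalent palladium ionises the allylic acetate and the resulting allylindium adds through C7 to the aldehyde in a chair transition state. The product expected from that geometry is the C8-epimeric hydroxy lactone F1. Mitsunobu esterification of F1 with 23 (PPh3, DIAD, toluene, 0 °C) inverts C8 and comes back to the route at 24. The same Mitsunobu step rescues the samarium route should it deliver F1.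

**Most likely to fail, 2: step 12 (acetonide removal beside the trisubstituted epoxide).** Even PPTS/MeOH may open the epoxide or shift the silyl group. Fallback: setting out from 15, the aldehyde partner is changed to acrolein under ligand-controlled catalytic Nozaki–Hiyama–Kishi conditions (CrCl2 10 mol% with a chiral oxazoline–sulfonamide ligand, NiCl2 1 mol%, Mn, Me3SiCl, LiCl, MeCN; mildly acidic work-up). This gives the bis-allylic alcohol F2 with C9 set by the ligand. TBSOTf/2,6-lutidine converts it into the silyl ether F3. OsO4 (2 mol%), NaIO4 and 2,6-lutidine in dioxane/H2O then cleave only the electron-rich terminal vinyl group under neutral conditions, which comes back to the route at 20 with no acid used.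

**Most likely to fail, 3: step 10 (Felkin selectivity at C9).** Alkenylchromium additions to glyceraldehyde acetonide are often only moderately selective. Fallback: setting out from 17 as its C9-epimer mixture, Dess–Martin oxidation gives the ketone F4. Zn(BH4)2 in Et2O at −30 °C then reduces it 1,2-selectively under chelation control (zinc bridging the ketone and the dioxolane oxygen, hydride from the face opposite the dioxolane CH2), which gives the anti alcohol and comes back to the route at 17 as a single epimer.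

## Further compounds

F1 | step 13 | methyl (1(10)E,4R,5S,6S,7R,8R,9R)-9-(tert-butyldimethylsilyloxy)-4,5-epoxy-8-hydroxygermacra-1(10),11(13)-dien-6,12-olid-14-oate (C8 epimer of 21) | C=C1C(=O)O[C@H]2[C@H]1[C@@H](O)[C@H](O[Si](C)(C)C(C)(C)C)/C(C(=O)OC)=C\CC[C@@]1(C)O[C@@H]21
F2 | step 12 | methyl (2E)-5-{(2R,3S)-3-[(2S)-4-(acetoxymethyl)-5-oxo-2,5-dihydrofuran-2-yl]-2-methyloxiran-2-yl}-2-[(1S)-1-hydroxyprop-2-en-1-yl]pent-2-enoate | C=C[C@H](O)/C(C(=O)OC)=C\CC[C@@]1(C)O[C@H]1[C@H]1OC(=O)C(COC(C)=O)=C1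
F3 | step 12 | methyl (2E)-5-{(2R,3S)-3-[(2S)-4-(acetoxymethyl)-5-oxo-2,5-dihydrofuran-2-yl]-2-methyloxiran-2-yl}-2-[(1S)-1-(tert-butyldimethylsilyloxy)prop-2-en-1-yl]pent-2-enoate | C=C[C@H](O[Si](C)(C)C(C)(C)C)/C(C(=O)OC)=C\CC[C@@]1(C)O[C@H]1[C@H]1OC(=O)C(COC(C)=O)=C1
F4 | step 10 | methyl (2E)-5-{(2R,3S)-3-[(2S)-4-(acetoxymethyl)-5-oxo-2,5-dihydrofuran-2-yl]-2-methyloxiran-2-yl}-2-[(4S)-2,2-dimethyl-1,3-dioxolane-4-carbonyl]pent-2-enoate | CC1(C)OC[C@H](O1)C(=O)/C(C(=O)OC)=C\CC[C@@]1(C)O[C@H]1[C@H]1OC(=O)C(COC(C)=O)=C1
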